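**Retrosynthetic overview**
1. The tetronic acid ring is closed last, by Lacey–Dieckmann condensation of the acyclic α-propionyloxy ester 22, which already carries the C5 stereocentre.
2. The triene is cut at the C5'–C6' sp2–sp2 bond: Negishi union of the (Z,E)-dienyl iodide 8 with the alkenylzinc made from the East iodide 19.
3. Key step, replacing the usual tetronate C5-alkylation or chiral-pool hydroxy acid plus Wittig: an asymmetric hetero-Diels–Alder of ethyl glyoxylate with 1-ethoxy-3-methylbutadiene builds a temporary dihydropyran that sets C5 (R) and locks the Z trisubstituted alkene; a ring-opening Takai iodo-olefination then unveils the Z,E-diene and the free carbinol.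
4. East half: both furans are bought; 3-furyllithium adds to 4-bromofurfural, the carbinol is deoxygenated, and an alkyl Negishi coupling attaches the pent-3-ynyl chain.
5. Ring order: furans (purchased) → temporary dihydropyran (formed in step 2, opened in step 4) → tetronic acid (step 12).

Assumption: the target is made as the 4-hydroxy (enol) tautomer drawn in the SMILES; its stereocentre is (5R) and the side-chain alkenes are 2Z,4E,6E.

**Route**

Step 1
Reactants: 1 1,1-diethoxy-3-methylbut-2-ene
Product: 2 (1E)-1-ethoxy-3-methylbuta-1,3-diene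
Conditions: n-BuLi/KOt-Bu (1.1 equiv each), THF, −95 → −78 °C; H2O
Reagents that add atoms: none
Why: Superbase-promoted conjugate (1,4-) elimination of an α,β-unsaturated acetal: γ-deprotonation at a methyl group expels ethoxide and gives the 1-alkoxydiene as the E enol ether, the geometry that can reach the s-cis conformation for cycloaddition.

Step 2
Reactants: 2 (1E)-1-ethoxy-3-methylbuta-1,3-diene, 3 ethyl glyoxylate (freshly distilled)
Product: 4 ethyl (2R,6S)-6-ethoxy-4-methyl-3,6-dihydro-2H-pyran-2-carboxylate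
Conditions: (R)-BINOL/TiCl2(OiPr)2 (10 mol%), 4 Å MS, CH2Cl2, −55 → −30 °C
Reagents that add atoms: none
Why: BINOL–titanium-catalysed asymmetric hetero-Diels–Alder reaction of a glyoxylate with a 1-alkoxydiene: the unsubstituted diene terminus attacks the Re face of the chelated aldehyde (same facial sense as the glyoxylate-ene reaction with this catalyst), so C2 is formed R in the endo (cis) adduct, and the six-membered ring forces the new trisubstituted alkene into the cis arrangement that becomes the Z alkene of the target.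

Step 3
Reactants: 4 ethyl (2R,6S)-6-ethoxy-4-methyl-3,6-dihydro-2H-pyran-2-carboxylate
Product: 5 ethyl (2R)-6-hydroxy-4-methyl-3,6-dihydro-2H-pyran-2-carboxylate (both C6 anomers)
Conditions: 1 M HCl (aq)/THF (1:4), 0 °C → rt
Reagents that add atoms: water, O
Why: Mild acid hydrolysis of the allylic mixed acetal through its allyl-stabilised oxocarbenium ion; C2 is not involved and the C6 centre is deliberately erased.

Step 4
Reactants: 5 ethyl (2R)-6-hydroxy-4-methyl-3,6-dihydro-2H-pyran-2-carboxylate
Product: 7 ethyl (2R,4Z,6E)-2-hydroxy-7-iodo-4-methylhepta-4,6-dienoate, via open-chain hydroxy enal 6 (not isolated)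
Conditions: CrCl2 (8 equiv), CHI3 (3 equiv), THF/1,4-dioxane (1:6), 0 °C → rt, dark
Reagents that add atoms: iodoform, IC(I)I
Why: Ring-opening Takai iodo-olefination: the lactol equilibrates with the Z-configured δ-hydroxy enal 6, whose aldehyde is trapped by the geminal dichromium carbenoid formed from CHI3 and divalent chromium to give the E vinyl iodide, while the near-neutral conditions leave the ring-derived Z alkene and the C2 carbinol untouched.

Step 5
Reactants: 7 ethyl (2R,4Z,6E)-2-hydroxy-7-iodo-4-methylhepta-4,6-dienoate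
Product: 8 ethyl (2R,4Z,6E)-7-iodo-4-methyl-2-(propanoyloxy)hepta-4,6-dienoate
Conditions: (EtCO)2O, Et3N, DMAP (10 mol%), CH2Cl2, 0 °C
Reagents that add atoms: propionic anhydride, CCC(=O)OC(=O)CC
Why: DMAP-catalysed O-acylation (Steglich-type acyl transfer) installs the three carbons of the future tetronic acid without touching the stereocentre and masks the hydroxyl for the organozinc coupling.

Step 6
Reactants: 9 3-bromofuran, 10 4-bromofuran-2-carbaldehyde
Product: 12 (4-bromofuran-2-yl)(furan-3-yl)methanol, via 3-furyllithium 11 (not isolated)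
Conditions: n-BuLi (1.05 equiv), THF, −78 °C; then 10, −78 °C; H2O
Reagents that add atoms: none
Why: Bromine–lithium exchange followed by 1,2-addition to the aldehyde, which at −78 °C outpaces both the 3→2 lithium shift of the furyllithium and exchange at the β-bromide of 10; the racemic carbinol centre is removed in the next step.

Step 7
Reactants: 12 (4-bromofuran-2-yl)(furan-3-yl)methanol
Product: 13 4-bromo-2-(furan-3-ylmethyl)furan
Conditions: Et3SiH (3 equiv), CF3CO2H (5 equiv), CH2Cl2, −20 → 0 °C
Reagents that add atoms: none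
Why: Ionic hydrogenation: the doubly furyl-stabilised carbocation forms readily and is captured by silane hydride faster than it can alkylate another furan.

Step 8
Reactants: 14 pent-3-yn-1-ol
Product: 15 5-iodopent-2-yne
Conditions: PPh3, imidazole, I2, CH2Cl2, 0 °C → rt
Reagents that add atoms: iodine, [I][I]
Why: Appel-type iodination: SN2 displacement of the alkoxyphosphonium ion by iodide at a primary carbon.

Step 9
Reactants: 15 5-iodopent-2-yne, 13 4-bromo-2-(furan-3-ylmethyl)furan
Product: 17 2-(furan-3-ylmethyl)-4-(pent-3-yn-1-yl)furan, via pent-3-yn-1-ylzinc iodide 16 (not isolated)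
Conditions: Zn dust (activated with BrCH2CH2Br, Me3SiCl), THF, 40 °C; decant; then 13, Pd(OAc)2 (2 mol%), SPhos (4 mol%), THF, rt → 45 °C
Reagents that add atoms: none
Why: Zinc insertion into the primary iodide then sp3–sp2 Negishi coupling with the β-bromofuran; the bulky biarylphosphine makes reductive elimination faster than β-hydride elimination and the internal alkyne is inert.

Step 10
Reactants: 17 2-(furan-3-ylmethyl)-4-(pent-3-yn-1-yl)furan
Product: 19 2-(furan-3-ylmethyl)-4-[(3E)-4-iodopent-3-en-1-yl]furan, via alkenylzirconocene chloride 18 (not isolated)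
Conditions: Cp2Zr(H)Cl (1.5 equiv), THF, 50 °C, 1 h; then I2 (1.5 equiv), THF, −20 → 0 °C
Reagents that add atoms: iodine, [I][I]
Why: Schwartz hydrozirconation is a syn addition, and equilibration with excess Zr–H at 50 °C moves zirconium to the less hindered methyl-bearing carbon (typically ≥10:1); iodinolysis with retention then gives the E trisubstituted iodide.

Step 11
Reactants: 19 2-(furan-3-ylmethyl)-4-[(3E)-4-iodopent-3-en-1-yl]furan, 8 ethyl (2R,4Z,6E)-7-iodo-4-methyl-2-(propanoyloxy)hepta-4,6-dienoate
Product: 22 ethyl (2R,4Z,6E,8E)-11-[5-(furan-3-ylmethyl)furan-3-yl]-4,8-dimethyl-2-(propanoyloxy)undeca-4,6,8-trienoate, via alkenyllithium 20 (not isolated), via alkenylzinc chloride 21 (not isolated)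
Conditions: t-BuLi (2.05 equiv), Et2O, −78 °C; ZnCl2 (1.1 equiv, THF), −78 → 0 °C; then 8 (0.8 equiv), Pd(PPh3)4 (5 mol%), THF, rt
Reagents that add atoms: none
Why: Iodine–lithium exchange, transmetalation to zinc and Negishi coupling with zerovalent palladium all proceed with retention at both sp2 carbons, so the 4Z,6E,8E triene is assembled from stereodefined halves, and the organozinc tolerates both esters.

Step 12
Reactants: 22 ethyl (2R,4Z,6E,8E)-11-[5-(furan-3-ylmethyl)furan-3-yl]-4,8-dimethyl-2-(propanoyloxy)undeca-4,6,8-trienoate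
Product: 23 (5R)-5-[(2Z,4E,6E)-9-[5-(furan-3-ylmethyl)furan-3-yl]-2,6-dimethylnona-2,4,6-trien-1-yl]-4-hydroxy-3-methylfuran-2(5H)-one
Conditions: LiN(SiMe3)2 (2.5 equiv), THF, −78 → 0 °C; then cold 1 M HCl to pH 3
Reagents that add atoms: none
Why: Lacey–Dieckmann (intramolecular Claisen) condensation: the propionate enolate attacks the ethyl ester in a 5-exo closure and the tetronate anion is the thermodynamic sink, so at low temperature with the amide base the C5–H is not epimerised and the R centre from step 2 is carried into the target.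

**Compound list**
1 | 1,1-diethoxy-3-methylbut-2-ene | CCOC(OCC)C=C(C)C | starting material
2 | (1E)-1-ethoxy-3-methylbuta-1,3-diene | CCO/C=C/C(C)=C | intermediate
3 | ethyl glyoxylate (ethyl 2-oxoacetate) | CCOC(=O)C=O | starting material
4 | ethyl (2R,6S)-6-ethoxy-4-methyl-3,6-dihydro-2H-pyran-2-carboxylate | CCOC(=O)[C@H]1CC(C)=C[C@@H](OCC)O1 | intermediate
5 | ethyl (2R)-6-hydroxy-4-methyl-3,6-dihydro-2H-pyran-2-carboxylate (both C6 anomers) | CCOC(=O)[C@H]1CC(C)=CC(O)O1 | intermediate
6 | ethyl (2R,4Z)-2-hydroxy-4-methyl-6-oxohex-4-enoate | CCOC(=O)[C@@H](C\C(C)=C/C=O)O | intermediate (not isolated)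
7 | ethyl (2R,4Z,6E)-2-hydroxy-7-iodo-4-methylhepta-4,6-dienoate | CCOC(=O)[C@@H](C\C(C)=C/C=C/I)O | intermediate
8 | ethyl (2R,4Z,6E)-7-iodo-4-methyl-2-(propanoyloxy)hepta-4,6-dienoate | CCOC(=O)[C@@H](C\C(C)=C/C=C/I)OC(=O)CC | intermediate
9 | 3-bromofuran | Brc1ccoc1 | starting material
10 | 4-bromofuran-2-carbaldehyde | O=Cc1cc(Br)co1 | starting material
11 | furan-3-yllithium | [Li]c1ccoc1 | intermediate (not isolated)
12 | (4-bromofuran-2-yl)(furan-3-yl)methanol (racemic) | OC(c1cc(Br)co1)c1ccoc1 | intermediate
13 | 4-bromo-2-(furan-3-ylmethyl)furan | Brc1coc(Cc2ccoc2)c1 | intermediate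
14 | pent-3-yn-1-ol | CC#CCCO | starting material
15 | 5-iodopent-2-yne | CC#CCCI | intermediate
16 | pent-3-yn-1-ylzinc iodide | CC#CCC[Zn]I | intermediate (not isolated)
17 | 2-(furan-3-ylmethyl)-4-(pent-3-yn-1-yl)furan | CC#CCCc1coc(Cc2ccoc2)c1 | intermediate
18 | chlorobis(cyclopentadienyl)[(2E)-5-[5-(furan-3-ylmethyl)furan-3-yl]pent-2-en-2-yl]zirconium (cyclopentadienyl rings drawn σ-bound) | C/C(=C\CCc1coc(Cc2ccoc2)c1)[Zr](Cl)(C1C=CC=C1)C1C=CC=C1 | intermediate (not isolated)
19 | 2-(furan-3-ylmethyl)-4-[(3E)-4-iodopent-3-en-1-yl]furan | C/C(I)=C\CCc1coc(Cc2ccoc2)c1 | intermediate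
20 | [(2Z)-5-[5-(furan-3-ylmethyl)furan-3-yl]pent-2-en-2-yl]lithium (same geometry as 19; the letter changes because Li ranks below CH3) | C/C([Li])=C\CCc1coc(Cc2ccoc2)c1 | intermediate (not isolated)
21 | chloro[(2E)-5-[5-(furan-3-ylmethyl)furan-3-yl]pent-2-en-2-yl]zinc | C/C([Zn]Cl)=C\CCc1coc(Cc2ccoc2)c1 | intermediate (not isolated)
22 | ethyl (2R,4Z,6E,8E)-11-[5-(furan-3-ylmethyl)furan-3-yl]-4,8-dimethyl-2-(propanoyloxy)undeca-4,6,8-trienoate | CCOC(=O)[C@@H](C\C(C)=C/C=C/C(C)=C/CCc1coc(Cc2ccoc2)c1)OC(=O)CC | intermediate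
23 | (5R)-5-[(2Z,4E,6E)-9-[5-(furan-3-ylmethyl)furan-3-yl]-2,6-dimethylnona-2,4,6-trien-1-yl]-4-hydroxy-3-methylfuran-2(5H)-one (CNP0176158.2) | CC1=C(O)[C@@H](C\C(C)=C/C=C/C(C)=C/CCc2coc(Cc3ccoc3)c2)OC1=O | target

**Totals**
Total step count: 12. Longest linear sequence: 7 steps (1, 2, 3, 4, 5, 11, 12). The East branch is 6 steps (6, 7, 9, 10, 11, 12).

**Three steps most likely to fail, each with a fallback**

Step 2 (asymmetric hetero-Diels–Alder). The diene also has an isopropenyl unit, so a glyoxylate-ene or open-chain aldol pathway could compete, and the enantioselectivity with this particular diene is an extrapolation from 1-methoxybutadiene. The fallback sets out from ethyl glyoxylate 3 and comes back at 4. The same (R)-BINOL/TiCl2(OiPr)2 catalyst is used in its best-established mode, the glyoxylate-ene reaction with 2-methylpropene, to give ethyl (2R)-2-hydroxy-4-methylpent-4-enoate F1. PPTS-catalysed transacetalisation of F1 with acrolein diethyl acetal (toluene, 40 °C, ethanol removed under reduced pressure) gives the mixed acetal ethyl (2R)-2-[(1-ethoxyprop-2-en-1-yl)oxy]-4-methylpent-4-enoate F2. Ring-closing metathesis of F2 with second-generation Grubbs catalyst RuCl2(=CHPh)(PCy3)(H2IMes) in CH2Cl2 at 40 °C closes the same dihydropyran with the cis ring alkene. It gives 4 together with its C6 epimer ethyl (2R,6R)-6-ethoxy-4-methyl-3,6-dihydro-2H-pyran-2-carboxylate F3; both are hydrolysed to 5 in step 3.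

Step 4 (Takai olefination on a lactol). The 2H-pyran-2-ol may open too slowly under neutral chromium conditions, and the E/Z ratio at the new alkene is not guaranteed. The fallback sets out from 5 and comes back at 7. Colvin homologation with Me3SiC(Li)N2 (2.2 equiv, THF, −78 → 0 °C) first opens the lactol as its lithium alkoxide and then converts the aldehyde into the terminal alkyne, giving ethyl (2R,4Z)-2-hydroxy-4-methylhept-4-en-6-ynoate F4. Cp2Zr(H)Cl (2.2 equiv, THF, 0 °C → rt) zirconates the hydroxyl and adds syn across the alkyne to form ethyl (2R,4Z,6E)-7-[chlorobis(cyclopentadienyl)zirconio]-2-{[chlorobis(cyclopentadienyl)zirconio]oxy}-4-methylhepta-4,6-dienoate F5, which is not isolated. Iodine then gives 7, with the E geometry fixed by the syn addition.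

Step 11 (Negishi union). The t-BuLi exchange is carried out in the presence of acidic furan α-hydrogens and the bis-furyl methylene, and the alkenyllithium could be quenched internally before it reaches zinc. The fallback sets out from 19 and comes back at 22, and avoids organolithiums. Miyaura borylation of 19 (B2pin2, PdCl2(PPh3)2, PPh3, KOPh, toluene, 50 °C) gives 2-[(2Z)-5-[5-(furan-3-ylmethyl)furan-3-yl]pent-2-en-2-yl]-4,4,5,5-tetramethyl-1,3,2-dioxaborolane F6, which has the same geometry as 19. Suzuki–Miyaura coupling of F6 with iodide 8 (PdCl2(dppf), K3PO4, THF/H2O 10:1, rt) gives 22.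

**Further compounds**
F1 | step 2 | ethyl (2R)-2-hydroxy-4-methylpent-4-enoate | CCOC(=O)[C@@H](CC(C)=C)O
F2 | step 2 | ethyl (2R)-2-[(1-ethoxyprop-2-en-1-yl)oxy]-4-methylpent-4-enoate (acetal epimers) | CCOC(=O)[C@@H](CC(C)=C)OC(OCC)C=C
F3 | step 2 | ethyl (2R,6R)-6-ethoxy-4-methyl-3,6-dihydro-2H-pyran-2-carboxylate | CCOC(=O)[C@H]1CC(C)=C[C@H](OCC)O1
F4 | step 4 | ethyl (2R,4Z)-2-hydroxy-4-methylhept-4-en-6-ynoate | CCOC(=O)[C@@H](C\C(C)=C/C#C)O
F5 | step 4 | ethyl (2R,4Z,6E)-7-[chlorobis(cyclopentadienyl)zirconio]-2-{[chlorobis(cyclopentadienyl)zirconio]oxy}-4-methylhepta-4,6-dienoate | CCOC(=O)[C@@H](C\C(C)=C/C=C/[Zr](Cl)(C1C=CC=C1)C1C=CC=C1)O[Zr](Cl)(C1C=CC=C1)C1C=CC=C1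
F6 | step 11 | 2-[(2Z)-5-[5-(furan-3-ylmethyl)furan-3-yl]pent-2-en-2-yl]-4,4,5,5-tetramethyl-1,3,2-dioxaborolane | C/C(B1OC(C)(C)C(C)(C)O1)=C\CCc1coc(Cc2ccoc2)c1
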